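**Retrosynthetic overview**
Target 10 ⇒ (benzoylation of the primary allylic OH; Luche reduction) ⇒ dienal 8, which already holds the whole carbocycle with C7 at the aldehyde level.
Feature used: the single ring C1–C6 with exocyclic C7 on C1, diene C1=C2–C3=C4, C5–OBz and C6–OH trans. Cutting C1–C6 and C3=C4 gives a four-carbon unit C7–C1–C2–C3 (crotonaldehyde 5) and a three-carbon unit C4–C5–C6 (2-benzoyloxymalonaldehyde, carried as mono-acetal 4).
Ring formation (step 4, the only ring): amine-catalysed aldol through the dienamine α-carbon (C1–C6), then vinylogous aldol condensation through the γ-carbon (C3=C4); C6 from the catalyst, C5 dynamic.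
4 ⇒ ozonolysis of allylic benzoate 3 ⇒ alcohol 2 ⇒ vinyl Grignard addition to 2,2-dimethoxyacetaldehyde 1.

Key step: step 4

Remark: atoms are numbered C1 (ring carbon bearing exocyclic C7), C2–C4 (diene CH), C5 (CH–OBz), C6 (CH–OH); the target is the trans (5R,6R) isomer.
Remark: free 2-(benzoyloxy)propanedial is a fully enolised vinylogous acid that would trap the amine as a vinylogous formamide and add through C2 or O to the iminium ion of 5. It is therefore used with one formyl group masked as the dimethyl acetal (4), and the second formyl group is released in the flask after the first C–C bond has formed.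
Remark: 1 is sold as an aqueous solution and is used after extraction, drying and distillation.

Step 1
Reactants: 1 2,2-dimethoxyacetaldehyde
Product: 2 rac-1,1-dimethoxybut-3-en-2-ol
Conditions: CH2=CHMgBr, THF, −78 to 0 °C; aq. NH4Cl
Reagents that add atoms: vinylmagnesium bromide, C=C[Mg]Br
Why: Grignard addition to the only electrophilic carbon of 1 (the acetal is inert) should give the allylic alcohol, left racemic on purpose because this carbon becomes the epimerisable C5.

Step 2
Reactants: 2 rac-1,1-dimethoxybut-3-en-2-ol
Product: 3 rac-1,1-dimethoxybut-3-en-2-yl benzoate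
Conditions: BzCl, pyridine, DMAP (cat.), CH2Cl2, 0 °C
Reagents that add atoms: benzoyl chloride, O=C(Cl)c1ccccc1
Why: Nucleophilic acyl substitution on a secondary alcohol under pyridine/DMAP catalysis installs the C5 benzoate that is carried to the target.

Step 3
Reactants: 3 rac-1,1-dimethoxybut-3-en-2-yl benzoate
Product: 4 rac-1,1-dimethoxy-3-oxopropan-2-yl benzoate
Conditions: O3, CH2Cl2, −78 °C; then Me2S, −78 to 23 °C; used crude
Reagents that add atoms: ozone, [O-][O+]=O
Why: Ozonolysis with reductive work-up cleaves the terminal alkene to the aldehyde without touching acetal or ester, and the sensitive aldehyde is not purified so that it cannot lose methanol.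

Step 4
Reactants: 4 rac-1,1-dimethoxy-3-oxopropan-2-yl benzoate; 5 (E)-but-2-enal (crotonaldehyde)
Product: 8 (5R,6R)-5-(benzoyloxy)-6-hydroxycyclohexa-1,3-diene-1-carbaldehyde, via aldol adduct acetal 6 (not isolated), via hydroxy dialdehyde 7 (not isolated)
Conditions: (S)-proline (30 mol%), DMF, 4 °C, 5 (2 equiv) added over 24 h; then 1 M aq. HCl (0.5 equiv), 23 °C; then NaOAc (0.6 equiv), 23 °C
Reagents that add atoms: none
Why: Proposed new method: (S)-proline converts 5 into a dienamine whose α-carbon (C1) adds to the free formyl group of 4 through the hydrogen-bonded chair-like transition state of proline aldol reactions, and double-bond isomerisation with hydrolysis leaves the Morita–Baylis–Hillman-type adduct 6; aqueous acid then frees the C4 formyl group (7), the amine re-forms the cross-conjugated dienamine of the 2-substituted enal, its γ-carbon (C3) attacks C4 and E1cB loss of water gives C3=C4 of dienal 8. The closest known reaction types are proline-mediated dienamine α-additions of enals (intramolecular Morita–Baylis–Hillman-type cyclisation of enal aldehydes, aza-Morita–Baylis–Hillman-type Mannich reaction with imines) and amine-catalysed formal [3+3] annulations of enals, but an intermolecular aldol with an aldehyde acceptor followed by vinylogous aldol condensation to a cyclohexadienal has not been shown. The single ring closes in a 6-(enolendo)-exo-trig vinylogous aldol addition. C6 is set by the catalyst (attack on the re face of the acceptor formyl group, predicted 6R), whereas C5 is left open in the aldol and becomes epimerisable once it stands α to the freed formyl group in 7, so that the threo epimer, which can close with both C–O bonds pseudo-equatorial, should be drained to the trans product. The step needs cross- rather than self-aldolisation of 5, attack of the dienamine through Cα before Cγ, and survival of the C6 hydroxyl: the acetal in 4 secures the first by offering one non-enolised, α-branched, inductively activated formyl group that can be neither aldol donor nor vinylogous acid, the second rests on the known α-preference of proline dienamines towards carbonyl electrophiles, and the third on buffered conditions at or below 23 °C that keep 8 from aromatising.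

Step 5
Reactants: 8 (5R,6R)-5-(benzoyloxy)-6-hydroxycyclohexa-1,3-diene-1-carbaldehyde
Product: 9 (1R,6R)-6-hydroxy-5-(hydroxymethyl)cyclohexa-2,4-dien-1-yl benzoate
Conditions: NaBH4, CeCl3·7H2O, MeOH, −78 °C
Reagents that add atoms: none
Why: Luche reduction should deliver hydride 1,2 to the conjugated aldehyde at low temperature and leave the benzoate, the diene and both stereocentres untouched.

Step 6
Reactants: 9 (1R,6R)-6-hydroxy-5-(hydroxymethyl)cyclohexa-2,4-dien-1-yl benzoate
Product: 10 [(5R,6R)-5-(benzoyloxy)-6-hydroxycyclohexa-1,3-dien-1-yl]methyl benzoate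
Conditions: BzCl (1.05 equiv), 2,4,6-collidine, CH2Cl2, −78 to −30 °C
Reagents that add atoms: benzoyl chloride, O=C(Cl)c1ccccc1
Why: Kinetically selective nucleophilic acyl substitution at the unhindered primary allylic hydroxyl over the flanked secondary C6 hydroxyl, with a weak hindered base that should not promote 1,2-acyl migration.

**Compound list**
1 | 2,2-dimethoxyacetaldehyde | COC(OC)C=O | starting material
2 | rac-1,1-dimethoxybut-3-en-2-ol | C=CC(O)C(OC)OC | intermediate
3 | rac-1,1-dimethoxybut-3-en-2-yl benzoate | C=CC(OC(=O)c1ccccc1)C(OC)OC | intermediate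
4 | rac-1,1-dimethoxy-3-oxopropan-2-yl benzoate (2-(benzoyloxy)propanedial mono(dimethyl acetal)) | O=CC(OC(=O)c1ccccc1)C(OC)OC | intermediate
5 | (E)-but-2-enal (crotonaldehyde) | C/C=C/C=O | starting material
6 | (3R,4E)-4-formyl-3-hydroxy-1,1-dimethoxyhex-4-en-2-yl benzoate (both C2 epimers; not isolated) | C/C=C(/C=O)[C@@H](O)C(OC(=O)c1ccccc1)C(OC)OC | intermediate
7 | (3R,4E)-4-formyl-3-hydroxy-1-oxohex-4-en-2-yl benzoate (C2 epimers in equilibrium; not isolated) | C/C=C(/C=O)[C@@H](O)C(OC(=O)c1ccccc1)C=O | intermediate
8 | (5R,6R)-5-(benzoyloxy)-6-hydroxycyclohexa-1,3-diene-1-carbaldehyde | O=CC1=CC=C[C@@H](OC(=O)c2ccccc2)[C@@H]1O | intermediate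
9 | (1R,6R)-6-hydroxy-5-(hydroxymethyl)cyclohexa-2,4-dien-1-yl benzoate | OCC1=CC=C[C@@H](OC(=O)c2ccccc2)[C@@H]1O | intermediate
10 | [(5R,6R)-5-(benzoyloxy)-6-hydroxycyclohexa-1,3-dien-1-yl]methyl benzoate | O=C(OCC1=CC=C[C@@H](OC(=O)c2ccccc2)[C@@H]1O)c1ccccc1 | target

Total step count: 6. Longest linear sequence: 6 steps (1 → 10).

**Steps most likely to fail**

Step 4 (proposed new method). Several processes can defeat it:
- loss of methanol from 4 and capture of the amine as a vinylogous formamide;
- self-annulation of crotonaldehyde outrunning the cross-aldol;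
- elimination of the C6 hydroxyl with aromatisation;
- failure of C5 to equilibrate before ring closure, giving a cis/trans mixture.

The fallback makes the same two ring bonds one after the other by known reactions. It sets out from crotonaldehyde 5 (with commercial hex-5-enal as second component) and comes back at 8. Hex-5-enal is α-benzoyloxylated with dibenzoyl peroxide under diarylprolinol silyl ether catalysis (known enamine α-oxidation, catalyst enantiomer chosen for the 2R aldehyde) to (2R)-1-oxohex-5-en-2-yl benzoate F1. Cross-metathesis of F1 with 5 (second-generation Hoveyda–Grubbs catalyst, CH2Cl2, 40 °C) gives (2R,5E)-1,7-dioxohept-5-en-2-yl benzoate F2. (S)-Proline then forms C1–C6 by the known intramolecular Morita–Baylis–Hillman-type aldol cyclisation of hept-2-enedials to (5R,6R)-5-(benzoyloxy)-6-hydroxycyclohex-1-ene-1-carbaldehyde F3, with C6 under catalyst control and any cis epimer removed by chromatography. TBSOTf/Et3N converts F3 into the silyl ether and silyl dienol ether (1R,2R)-2-[(tert-butyldimethylsilyl)oxy]-3-{[(tert-butyldimethylsilyl)oxy]methylidene}cyclohex-4-en-1-yl benzoate F4. Saegusa–Ito oxidation with Pd(OAc)2 in MeCN introduces C3=C4 and gives (5R,6R)-5-(benzoyloxy)-6-[(tert-butyldimethylsilyl)oxy]cyclohexa-1,3-diene-1-carbaldehyde F5, and HF·pyridine in THF removes the silyl ether to give 8.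

Step 6. Over-acylation of the secondary C6 hydroxyl or base-promoted migration of the C5 benzoate to O6 would erode the selectivity. The fallback protects C6 before the aldehyde is reduced; it sets out from 8, replaces steps 5 and 6, and comes back at 10. TESCl/imidazole in DMF at 0 °C gives (5R,6R)-5-(benzoyloxy)-6-[(triethylsilyl)oxy]cyclohexa-1,3-diene-1-carbaldehyde F6. Luche reduction gives (1R,6R)-5-(hydroxymethyl)-6-[(triethylsilyl)oxy]cyclohexa-2,4-dien-1-yl benzoate F7. Benzoylation of the only free hydroxyl (BzCl, pyridine) gives [(5R,6R)-5-(benzoyloxy)-6-[(triethylsilyl)oxy]cyclohexa-1,3-dien-1-yl]methyl benzoate F8, and HF·pyridine releases 10.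

Step 3. β-Elimination of methanol from aldehyde 4 (E1cB through the acidic C–H next to the formyl group) during work-up or storage would destroy the precursor. The fallback carries the masked formyl group as a cyclic acetal, whose ring opening by β-elimination is reversible; it sets out from 3 and comes back at 7. Acetal exchange (ethane-1,2-diol, TsOH cat., toluene, removal of methanol) gives rac-1-(1,3-dioxolan-2-yl)prop-2-en-1-yl benzoate F9. Ozonolysis as in step 3 gives rac-1-(1,3-dioxolan-2-yl)-2-oxoethyl benzoate F10. F10 takes the place of 4 in the first stage of step 4 and gives (2R,3E)-1-(1,3-dioxolan-2-yl)-3-formyl-2-hydroxypent-3-en-1-yl benzoate F11, whose acid hydrolysis in the same flask gives 7.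

**Further compounds**
F1 | step 4 | (2R)-1-oxohex-5-en-2-yl benzoate | C=CCC[C@@H](OC(=O)c1ccccc1)C=O
F2 | step 4 | (2R,5E)-1,7-dioxohept-5-en-2-yl benzoate | O=C/C=C/CC[C@@H](OC(=O)c1ccccc1)C=O
F3 | step 4 | (5R,6R)-5-(benzoyloxy)-6-hydroxycyclohex-1-ene-1-carbaldehyde | O=CC1=CCC[C@@H](OC(=O)c2ccccc2)[C@@H]1O
F4 | step 4 | (1R,2R)-2-[(tert-butyldimethylsilyl)oxy]-3-{[(tert-butyldimethylsilyl)oxy]methylidene}cyclohex-4-en-1-yl benzoate | CC(C)(C)[Si](C)(C)OC=C1C=CC[C@@H](OC(=O)c2ccccc2)[C@@H]1O[Si](C)(C)C(C)(C)C
F5 | step 4 | (5R,6R)-5-(benzoyloxy)-6-[(tert-butyldimethylsilyl)oxy]cyclohexa-1,3-diene-1-carbaldehyde | O=CC1=CC=C[C@@H](OC(=O)c2ccccc2)[C@@H]1O[Si](C)(C)C(C)(C)C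
F6 | step 6 | (5R,6R)-5-(benzoyloxy)-6-[(triethylsilyl)oxy]cyclohexa-1,3-diene-1-carbaldehyde | O=CC1=CC=C[C@@H](OC(=O)c2ccccc2)[C@@H]1O[Si](CC)(CC)CC
F7 | step 6 | (1R,6R)-5-(hydroxymethyl)-6-[(triethylsilyl)oxy]cyclohexa-2,4-dien-1-yl benzoate | OCC1=CC=C[C@@H](OC(=O)c2ccccc2)[C@@H]1O[Si](CC)(CC)CC
F8 | step 6 | [(5R,6R)-5-(benzoyloxy)-6-[(triethylsilyl)oxy]cyclohexa-1,3-dien-1-yl]methyl benzoate | O=C(OCC1=CC=C[C@@H](OC(=O)c2ccccc2)[C@@H]1O[Si](CC)(CC)CC)c1ccccc1
F9 | step 3 | rac-1-(1,3-dioxolan-2-yl)prop-2-en-1-yl benzoate | C=CC(OC(=O)c1ccccc1)C1OCCO1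
F10 | step 3 | rac-1-(1,3-dioxolan-2-yl)-2-oxoethyl benzoate | O=CC(OC(=O)c1ccccc1)C1OCCO1
F11 | step 3 | (2R,3E)-1-(1,3-dioxolan-2-yl)-3-formyl-2-hydroxypent-3-en-1-yl benzoate (both C1 epimers) | C/C=C(/C=O)[C@@H](O)C(OC(=O)c1ccccc1)C1OCCO1
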